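**Retrosynthetic overview**
1. Target 21 ⇐ hydride opening of epoxide 20 ⇐ reagent-controlled Shi epoxidation of cyclohexene 19. This C–O bond formation at the ring-A carbinol carbon is the key step.
2. 19 ⇐ sp3–sp2 Suzuki coupling of primary boronate 13 with enol triflate 18.
3. 13 ⇐ Matteson homologation ⇐ hydroboration of hydrindenol 10 (trans ring fusion and C3) ⇐ MeLi addition to enone 9.
4. 9 ⇐ aldol condensation (five-membered ring) ⇐ bromocyclohexanone 7 ⇐ new enantioselective bromocyclization of keto ester 6 (six-membered ring, C–Br, quaternary carbon).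
5. 18 ⇐ bromoketone 17 ⇐ the same bromocyclization on prenylated acetoacetate 15. Ring order: hydrindane six-ring, then five-ring; ring A is made separately.

Assumption: hex-1-en-5-yne, tert-butyl acetoacetate and prenyl bromide are taken as commercial; the ester-bearing C1 of 7, 8 and 16 is an epimer/enol mixture that is removed later; the catalyst antipode in steps 4 and 10 is the one that delivers Br+ to the Si face of C6.

**Step 1**
Reactants: 1 hex-1-en-5-yne
Product: 3 (E)-3-methylhepta-2,6-dien-1-ol, via alkenylalane 2 (not isolated)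
Conditions: Me3Al, Cp2ZrCl2 (cat.), CH2Cl2, 0 °C→rt; n-BuLi, THF, −78 °C; (CH2O)n, rt
Reagents that add atoms: trimethylaluminium C[Al](C)C; paraformaldehyde (as formaldehyde) C=O
Why: Negishi Zr-catalysed carboalumination adds Me–Al syn across the terminal alkyne and the alanate is hydroxymethylated with retention, which fixes the E alkene that later sets the Br/Me relative configuration.

**Step 2**
Reactants: 3 (E)-3-methylhepta-2,6-dien-1-ol
Product: 4 (E)-1-bromo-3-methylhepta-2,6-diene
Conditions: PBr3, Et2O, 0 °C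
Reagents that add atoms: phosphorus tribromide BrP(Br)Br
Why: SN2 bromination of the primary allylic alcohol at low temperature proceeds without allylic transposition or E/Z loss.

**Step 3**
Reactants: 4 (E)-1-bromo-3-methylhepta-2,6-diene; 5 tert-butyl acetoacetate
Product: 6 tert-butyl (E)-7-methyl-3-oxoundeca-6,10-dienoate
Conditions: NaH, THF, 0 °C; n-BuLi, −10 °C; then 4, 0 °C
Reagents that add atoms: none
Why: Weiler dianion alkylation; the γ-carbon of the acetoacetate dianion is the most nucleophilic site and displaces the allylic bromide by SN2.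

**Step 4**
Reactants: 6 tert-butyl (E)-7-methyl-3-oxoundeca-6,10-dienoate
Product: 7 tert-butyl (2S,3S)-3-bromo-2-(but-3-en-1-yl)-2-methyl-6-oxocyclohexane-1-carboxylate
Conditions: DBDMH (0.55 equiv), chiral BINOL-derived N-triflylthiophosphoramide (10 mol %), PhMe, −78 °C
Reagents that add atoms: 1,3-dibromo-5,5-dimethylhydantoin CC1(C)N(Br)C(=O)N(Br)C1=O
Why: Proposed new method: the chiral P=S Lewis base takes Br+ from DBDMH and passes it to the Si face of C6 of the E-trisubstituted alkene while its acidic N–H holds the enol of the β-keto ester, whose α-carbon opens the bromonium ion at the tertiary carbon anti to Br through a chair (Br equatorial, methyl axial, butenyl equatorial), giving the cis Br/Me pair with 2S,3S configuration; the monosubstituted alkene is too electron-poor to compete; closest known reactions are the thiophosphoramide/DBDMH enantioselective bromocyclization of homogeranylarenes and the Lewis acid or Hg(II) C-cyclization of polyene β-keto esters (cation–olefin polyene cyclization).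

**Step 5**
Reactants: 7 tert-butyl (2S,3S)-3-bromo-2-(but-3-en-1-yl)-2-methyl-6-oxocyclohexane-1-carboxylate
Product: 9 (7S,7aS)-7-bromo-7a-methyl-1,2,5,6,7,7a-hexahydro-4H-inden-4-one, via keto aldehyde 8 (not isolated)
Conditions: O3, CH2Cl2, −78 °C; Me2S; then TsOH·H2O (0.2 equiv), PhMe, 90 °C
Reagents that add atoms: none
Why: Ozonolysis unmasks the aldehyde, then acid removes the tert-butyl ester, the β-keto acid decarboxylates and the ring-ketone enol closes onto the aldehyde with dehydration (intramolecular aldol condensation of a 1,6-keto aldehyde), the only mode that can reach a conjugated enone; no stereocentre is touched.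

**Step 6**
Reactants: 9 (7S,7aS)-7-bromo-7a-methyl-1,2,5,6,7,7a-hexahydro-4H-inden-4-one
Product: 10 (4R,7S,7aS)-7-bromo-4,7a-dimethyl-2,4,5,6,7,7a-hexahydro-1H-inden-4-ol
Conditions: MeLi, CeCl3, THF, −78 °C
Reagents that add atoms: methyllithium [Li]C
Why: Organocerium 1,2-addition to the enone; methyl enters from the face opposite the syn-axial angular methyl (equatorial attack), which gives the axial tertiary OH with 4R configuration.

**Step 7**
Reactants: 10 (4R,7S,7aS)-7-bromo-4,7a-dimethyl-2,4,5,6,7,7a-hexahydro-1H-inden-4-ol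
Product: 12 (3R,3aS,4R,7S,7aS)-7-bromo-4,7a-dimethyl-3-(4,4,5,5-tetramethyl-1,3,2-dioxaborolan-2-yl)octahydro-1H-inden-4-ol, via alkylborane 11 (not isolated)
Conditions: BH3·SMe2 (3 equiv), THF, 0 °C→rt; then pinacol, rt
Reagents that add atoms: borane–dimethyl sulfide B.CSC; pinacol CC(C)(O)C(C)(C)O
Why: Hydroboration puts boron on the less substituted C3 and H on C3a in a syn addition from the face opposite both the angular methyl and the axial oxygen (as in Δ14-steroid hydroboration), which sets the trans ring fusion and C3; pinacol converts the monoalkylborane to the boronic ester.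

**Step 8**
Reactants: 12 (3R,3aS,4R,7S,7aS)-7-bromo-4,7a-dimethyl-3-(4,4,5,5-tetramethyl-1,3,2-dioxaborolan-2-yl)octahydro-1H-inden-4-ol
Product: 13 (3R,3aS,4R,7S,7aS)-7-bromo-4,7a-dimethyl-3-[(4,4,5,5-tetramethyl-1,3,2-dioxaborolan-2-yl)methyl]octahydro-1H-inden-4-ol
Conditions: BrCH2Cl, n-BuLi (2.5 equiv each), THF, −78 °C→rt
Reagents that add atoms: bromochloromethane ClCBr
Why: Matteson homologation; chloromethyllithium forms the boron ate complex and the secondary alkyl group migrates with retention, so the new CH2 stays on the same face.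

**Step 9**
Reactants: 14 1-bromo-3-methylbut-2-ene; 5 tert-butyl acetoacetate
Product: 15 tert-butyl 7-methyl-3-oxooct-6-enoate
Conditions: NaH, THF, 0 °C; n-BuLi, −10 °C; then 14, 0 °C
Reagents that add atoms: none
Why: Weiler dianion alkylation at the γ-carbon, as in step 3.

**Step 10**
Reactants: 15 tert-butyl 7-methyl-3-oxooct-6-enoate
Product: 16 tert-butyl (3S)-3-bromo-2,2-dimethyl-6-oxocyclohexane-1-carboxylate
Conditions: DBDMH (0.55 equiv), chiral BINOL-derived N-triflylthiophosphoramide (10 mol %, same antipode as step 4), PhMe, −78 °C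
Reagents that add atoms: 1,3-dibromo-5,5-dimethylhydantoin CC1(C)N(Br)C(=O)N(Br)C1=O
Why: Proposed new method: same catalytic bromocarbocyclization as step 4; the catalyst-bound Br+ adds to the Si face of C6 of the prenyl alkene and the H-bonded keto ester enol closes the chair at the tertiary carbon anti to Br, setting the 3S bromide; closest known reactions are the thiophosphoramide/DBDMH bromocyclization of homogeranylarenes and Lewis acid cyclizations of this keto ester class (cation–olefin cyclization).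

**Step 11**
Reactants: 16 tert-butyl (3S)-3-bromo-2,2-dimethyl-6-oxocyclohexane-1-carboxylate
Product: 17 (S)-4-bromo-3,3-dimethylcyclohexan-1-one
Conditions: TsOH·H2O (0.2 equiv), PhMe, 90 °C
Reagents that add atoms: none
Why: Acid cleavage of the tert-butyl ester and decarboxylation of the β-keto acid; the neopentylic C–Br stereocentre is untouched.

**Step 12**
Reactants: 17 (S)-4-bromo-3,3-dimethylcyclohexan-1-one
Product: 18 (4S)-4-bromo-5,5-dimethylcyclohex-1-en-1-yl trifluoromethanesulfonate
Conditions: KHMDS, THF, −78 °C; Comins' reagent, −78 °C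
Reagents that add atoms: N-(5-chloropyridin-2-yl)bis(trifluoromethanesulfonimide) FC(F)(F)S(=O)(=O)N(c1ccc(Cl)cn1)S(=O)(=O)C(F)(F)F
Why: Kinetic deprotonation at the unhindered C6 (not the CH2 next to the gem-dimethyl carbon) and O-triflation at −78 °C, cold enough that the enolate does not displace the neopentylic bromide.

**Step 13**
Reactants: 13 (3R,3aS,4R,7S,7aS)-7-bromo-4,7a-dimethyl-3-[(4,4,5,5-tetramethyl-1,3,2-dioxaborolan-2-yl)methyl]octahydro-1H-inden-4-ol; 18 (4S)-4-bromo-5,5-dimethylcyclohex-1-en-1-yl trifluoromethanesulfonate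
Product: 19 (3S,3aS,4R,7S,7aS)-7-bromo-3-{[(4S)-4-bromo-5,5-dimethylcyclohex-1-en-1-yl]methyl}-4,7a-dimethyloctahydro-1H-inden-4-ol
Conditions: Pd(OAc)2 (5 mol %), RuPhos (10 mol %), K3PO4, PhMe/H2O, 80 °C
Reagents that add atoms: none
Why: B-alkyl Suzuki–Miyaura coupling of the primary alkylboronate with the alkenyl triflate; the hindered secondary bromides do not undergo oxidative addition and no stereocentre is affected.

**Step 14**
Reactants: 19 (3S,3aS,4R,7S,7aS)-7-bromo-3-{[(4S)-4-bromo-5,5-dimethylcyclohex-1-en-1-yl]methyl}-4,7a-dimethyloctahydro-1H-inden-4-ol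
Product: 20 (3S,3aS,4R,7S,7aS)-7-bromo-3-{[(1S,4S,6R)-4-bromo-3,3-dimethyl-7-oxabicyclo[4.1.0]heptan-1-yl]methyl}-4,7a-dimethyloctahydro-1H-inden-4-ol
Conditions: D-fructose-derived Shi ketone (30 mol %), Oxone, K2CO3, Bu4NHSO4, MeCN/DMM/aq. buffer (pH 10.5), 0 °C
Reagents that add atoms: Oxone (potassium peroxymonosulfate) [K+].OOS(=O)(=O)[O-]
Why: Shi asymmetric epoxidation; the chiral dioxirane epoxidizes the trisubstituted cyclohexene through the spiro transition state on the face that gives the (1S,6R)-epoxide (same sense as 1-phenylcyclohexene to its R,R-oxide), so the C–O bond at the future carbinol carbon is set by the reagent and not by the weakly biased bromocyclohexene ring.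

**Step 15**
Reactants: 20 (3S,3aS,4R,7S,7aS)-7-bromo-3-{[(1S,4S,6R)-4-bromo-3,3-dimethyl-7-oxabicyclo[4.1.0]heptan-1-yl]methyl}-4,7a-dimethyloctahydro-1H-inden-4-ol
Product: 21 (3S,3aS,4R,7S,7aS)-7-bromo-3-{[(1S,4S)-4-bromo-1-hydroxy-3,3-dimethylcyclohexyl]methyl}-4,7a-dimethyloctahydro-1H-inden-4-ol
Conditions: LiAlH4, Et2O, 0 °C→rt; Rochelle salt work-up (no acid)
Reagents that add atoms: none
Why: Hydride opens the epoxide by SN2 at the secondary carbon in a trans-diaxial (Fürst–Plattner) sense, leaving the tertiary C–O bond with its configuration (axial OH cis to the equatorial Br); both bromides are flanked by quaternary carbons and resist hydride displacement.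

**Compound list**
1 | hex-1-en-5-yne | C#CCCC=C | starting material
2 | (E)-dimethyl(2-methylhexa-1,5-dien-1-yl)alane | C=CCC/C(C)=C/[Al](C)C | intermediate
3 | (E)-3-methylhepta-2,6-dien-1-ol | OC/C=C(\C)CCC=C | intermediate
4 | (E)-1-bromo-3-methylhepta-2,6-diene | BrC/C=C(\C)CCC=C | intermediate
5 | tert-butyl acetoacetate | CC(=O)CC(=O)OC(C)(C)C | starting material
6 | tert-butyl (E)-7-methyl-3-oxoundeca-6,10-dienoate | CC(C)(C)OC(=O)CC(=O)CC/C=C(\C)CCC=C | intermediate
7 | tert-butyl (2S,3S)-3-bromo-2-(but-3-en-1-yl)-2-methyl-6-oxocyclohexane-1-carboxylate | C=CCC[C@]1(C)[C@@H](Br)CCC(=O)C1C(=O)OC(C)(C)C | intermediate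
8 | tert-butyl (2S,3S)-3-bromo-2-methyl-6-oxo-2-(3-oxopropyl)cyclohexane-1-carboxylate | O=CCC[C@]1(C)[C@@H](Br)CCC(=O)C1C(=O)OC(C)(C)C | intermediate
9 | (7S,7aS)-7-bromo-7a-methyl-1,2,5,6,7,7a-hexahydro-4H-inden-4-one | C1CC=C2C(=O)CC[C@H](Br)[C@@]12C | intermediate
10 | (4R,7S,7aS)-7-bromo-4,7a-dimethyl-2,4,5,6,7,7a-hexahydro-1H-inden-4-ol | C1CC=C2[C@](C)(O)CC[C@H](Br)[C@@]12C | intermediate
11 | (3R,3aS,4R,7S,7aS)-3-boranyl-7-bromo-4,7a-dimethyloctahydro-1H-inden-4-ol | B[C@@H]2CC[C@]3(C)[C@@H](Br)CC[C@@](C)(O)[C@@H]23 | intermediate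
12 | (3R,3aS,4R,7S,7aS)-7-bromo-4,7a-dimethyl-3-(4,4,5,5-tetramethyl-1,3,2-dioxaborolan-2-yl)octahydro-1H-inden-4-ol | CC1(C)OB(OC1(C)C)[C@@H]2CC[C@]3(C)[C@@H](Br)CC[C@@](C)(O)[C@@H]23 | intermediate
13 | (3R,3aS,4R,7S,7aS)-7-bromo-4,7a-dimethyl-3-[(4,4,5,5-tetramethyl-1,3,2-dioxaborolan-2-yl)methyl]octahydro-1H-inden-4-ol | CC1(C)OB(OC1(C)C)C[C@@H]2CC[C@]3(C)[C@@H](Br)CC[C@@](C)(O)[C@@H]23 | intermediate
14 | 1-bromo-3-methylbut-2-ene (prenyl bromide) | CC(C)=CCBr | starting material
15 | tert-butyl 7-methyl-3-oxooct-6-enoate | CC(C)=CCCC(=O)CC(=O)OC(C)(C)C | intermediate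
16 | tert-butyl (3S)-3-bromo-2,2-dimethyl-6-oxocyclohexane-1-carboxylate | CC(C)(C)OC(=O)C1C(=O)CC[C@H](Br)C1(C)C | intermediate
17 | (S)-4-bromo-3,3-dimethylcyclohexan-1-one | O=C1CC[C@H](Br)C(C)(C)C1 | intermediate
18 | (4S)-4-bromo-5,5-dimethylcyclohex-1-en-1-yl trifluoromethanesulfonate | O=S(=O)(OC1=CC[C@H](Br)C(C)(C)C1)C(F)(F)F | intermediate
19 | (3S,3aS,4R,7S,7aS)-7-bromo-3-{[(4S)-4-bromo-5,5-dimethylcyclohex-1-en-1-yl]methyl}-4,7a-dimethyloctahydro-1H-inden-4-ol | CC1(C)CC(C[C@@H]2CC[C@]3(C)[C@@H](Br)CC[C@@](C)(O)[C@@H]23)=CC[C@@H]1Br | intermediate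
20 | (3S,3aS,4R,7S,7aS)-7-bromo-3-{[(1S,4S,6R)-4-bromo-3,3-dimethyl-7-oxabicyclo[4.1.0]heptan-1-yl]methyl}-4,7a-dimethyloctahydro-1H-inden-4-ol | CC1(C)C[C@]2(C[C@@H]3CC[C@]4(C)[C@@H](Br)CC[C@@](C)(O)[C@@H]34)O[C@@H]2C[C@@H]1Br | intermediate
21 | (3S,3aS,4R,7S,7aS)-7-bromo-3-{[(1S,4S)-4-bromo-1-hydroxy-3,3-dimethylcyclohexyl]methyl}-4,7a-dimethyloctahydro-1H-inden-4-ol | CC1(C)C[C@@](O)(C[C@@H]2CC[C@]3(C)[C@@H](Br)CC[C@@](C)(O)[C@@H]23)CC[C@@H]1Br | target

**Totals**
Total step count: 15. Longest linear sequence: 11 (steps 1–8, then 13–15).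

**Steps most likely to fail**

Step 4 (proposed new bromocyclization; risks are O- instead of C-cyclization and low ee). The fallback sets out from 3 and comes back at 7. Alcohol 3 is bromochlorinated at the allylic alkene by the known Ti/chiral Schiff-base-catalysed enantioselective bromochlorination of allylic alcohols (NBS, ClTi(Oi-Pr)3, ligand, hexanes, −20 °C) to (2S,3R)-2-bromo-3-chloro-3-methylhept-6-en-1-ol F1. F1 is converted with Tf2O and 2,6-lutidine to (2S,3R)-2-bromo-3-chloro-3-methylhept-6-en-1-yl trifluoromethanesulfonate F2, which alkylates the dianion of 5 to give tert-butyl (6S,7R)-6-bromo-7-chloro-7-methyl-3-oxoundec-10-enoate F3. Ionization of the tertiary chloride in HFIP with anti bromine participation gives the enantiopure bromonium ion, and the keto ester closes the ring to 7.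

Step 10 (same new method on the prenyl substrate). The fallback sets out from 5 and comes back at 16, with commercial 3-methylbut-2-en-1-ol in place of 14. The same known bromochlorination of 3-methylbut-2-en-1-ol gives (S)-2-bromo-3-chloro-3-methylbutan-1-ol F4. Triflation gives (S)-2-bromo-3-chloro-3-methylbutyl trifluoromethanesulfonate F5, and alkylation of the dianion of 5 gives tert-butyl (S)-6-bromo-7-chloro-7-methyl-3-oxooctanoate F6. Solvolysis in HFIP closes the ring to 16.

Step 13 (alkyl pinacol boronates transmetalate slowly; protodeboronation or triflate hydrolysis may win). The fallback sets out from 13 and 17 and comes back at 19 without palladium. Ketone 17 is condensed with 2,4,6-triisopropylbenzenesulfonyl hydrazide to (S)-N'-(4-bromo-3,3-dimethylcyclohexylidene)-2,4,6-triisopropylbenzenesulfonohydrazide F7. A Shapiro reaction (n-BuLi, −78→0 °C) gives [(4S)-4-bromo-5,5-dimethylcyclohex-1-en-1-yl]lithium F8, used in excess because one equivalent deprotonates the tertiary alcohol. F8 adds to boronate 13, and Zweifel olefination (I2, then NaOMe/MeOH) gives 19 with retention at the migrating CH2.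

**Further compounds**
F1 | step 4 | (2S,3R)-2-bromo-3-chloro-3-methylhept-6-en-1-ol | OC[C@H](Br)[C@](C)(Cl)CCC=C
F2 | step 4 | (2S,3R)-2-bromo-3-chloro-3-methylhept-6-en-1-yl trifluoromethanesulfonate | O=S(=O)(OC[C@H](Br)[C@](C)(Cl)CCC=C)C(F)(F)F
F3 | step 4 | tert-butyl (6S,7R)-6-bromo-7-chloro-7-methyl-3-oxoundec-10-enoate | CC(C)(C)OC(=O)CC(=O)CC[C@H](Br)[C@](C)(Cl)CCC=C
F4 | step 10 | (S)-2-bromo-3-chloro-3-methylbutan-1-ol | OC[C@H](Br)C(C)(C)Cl
F5 | step 10 | (S)-2-bromo-3-chloro-3-methylbutyl trifluoromethanesulfonate | O=S(=O)(OC[C@H](Br)C(C)(C)Cl)C(F)(F)F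
F6 | step 10 | tert-butyl (S)-6-bromo-7-chloro-7-methyl-3-oxooctanoate | CC(C)(C)OC(=O)CC(=O)CC[C@H](Br)C(C)(C)Cl
F7 | step 13 | (S)-N'-(4-bromo-3,3-dimethylcyclohexylidene)-2,4,6-triisopropylbenzenesulfonohydrazide | CC(C)c1cc(C(C)C)c(S(=O)(=O)NN=C2CC[C@H](Br)C(C)(C)C2)c(C(C)C)c1
F8 | step 13 | [(4S)-4-bromo-5,5-dimethylcyclohex-1-en-1-yl]lithium | [Li]C1=CC[C@H](Br)C(C)(C)C1
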